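**Retrosynthetic overview**
1. Target 44 ← acetate/silyl adjustment ← lactone 41 ← two hydroxyl-controlled ketone reductions and C7–O–C18 lactonisation of the ten-membered 2,7-diketone 37.
2. Feature used: the oxygenated carbons C2 and C7 lie 1,6 across the ten-membered ring and are linked on one side by C3–C4–C5(CO2Me)=C6 (cis). Ring C1–C10 is therefore ring B (C1, C2, C7, C8, C9, C10) fused to a cyclohexa-1,3-diene ester ring C (C2–C7) with the shared C2=C7 bond cut, so 37 ← ozonolysis of tricyclic dienoate 34.
3. 34 ← Birch reduction, dienyl triflate and methoxycarbonylation of anisole 27 ← aldol of aryl ketone 24 with propanoic acid (C8–C17); C9–O by Rubottom oxidation, C8=O by benzylic oxidation.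
4. Ring A stereocentres (C10, C11, C12, C14) ← hydroxyl-relayed reductions of the enone from an asymmetric Robinson annulation of 6-methoxy-1-methyl-2-tetralone with ethyl vinyl ketone (C1).
5. Ring order: B and aromatic C bought, A by annulation, C dearomatised, B and C merged into the ten-membered ring by C2=C7 scission, γ-lactone last.

Key step: step 21

Remark (numbering): ten-membered ring C1–C10 (C1 quaternary with methyl, C5 bears ester carbon C16, C7 is the lactone O–CH, C8 the tertiary carbinol); ring A is C1, C10–C14; lactone carbons are C17 (CHMe) and C18 (C=O); α is the face opposite the C1 methyl.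
Remark (assumption): the chiral-imine Michael addition of step 4 is taken to follow its usual sense of induction, so the (R)-amine is used; C17 is carried as an epimer mixture from step 16 and fixed in step 24.

**Step 1**
Reactants: 1 6-methoxy-2-tetralone; 2 pyrrolidine
Product: 3 1-(6-methoxy-3,4-dihydronaphthalen-2-yl)pyrrolidine
Conditions: p-TsOH (cat.), PhMe, reflux, Dean–Stark, N2
Reagents that add atoms: none
Why: Condensation with a secondary amine under azeotropic water removal should give the arene-conjugated enamine (Stork enamine formation), which fixes the nucleophilic site at the benzylic α-carbon.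

**Step 2**
Reactants: 3 1-(6-methoxy-3,4-dihydronaphthalen-2-yl)pyrrolidine
Product: 5 racemic 6-methoxy-1-methyl-2-tetralone, via iminium iodide 4 (not isolated)
Conditions: MeI, MeCN, 60 °C; then H2O, 60 °C
Reagents that add atoms: iodomethane CI; water O
Why: Stork enamine alkylation methylates only the benzylic carbon and hydrolysis of the iminium salt returns the ketone, whose new centre is left racemic on purpose because it is re-enolised in the next two steps.

**Step 3**
Reactants: 5 racemic 6-methoxy-1-methyl-2-tetralone; 6 (R)-1-phenylethylamine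
Product: 7 (R)-1-phenylethyl imine of 5
Conditions: p-TsOH (cat.), PhMe, reflux, Dean–Stark
Reagents that add atoms: none
Why: Ketimine condensation gives an imine that equilibrates with the arene-conjugated secondary enamine, so the labile benzylic centre is erased and both enantiomers of 5 converge.

**Step 4**
Reactants: 7 (R)-1-phenylethyl imine of 5; 8 ethyl vinyl ketone
Product: 10 (R)-6-methoxy-1-methyl-1-(3-oxopentyl)-3,4-dihydronaphthalen-2(1H)-one, via Michael adduct imine 9 (not isolated)
Conditions: THF, 25–40 °C, 3 d; then 20% aq AcOH, 25 °C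
Reagents that add atoms: water O
Why: Asymmetric Michael addition of the chiral secondary enamine tautomer through a compact chair-like aza-ene transition state with internal N–H transfer, in which the enone approaches the enamine face remote from the phenyl group of the auxiliary, should create the C1 quaternary centre in the required sense, and mild acid hydrolysis releases the 1,5-diketone and the amine.

**Step 5**
Reactants: 10 (R)-6-methoxy-1-methyl-1-(3-oxopentyl)-3,4-dihydronaphthalen-2(1H)-one
Product: 12 (S)-7-methoxy-1,4a-dimethyl-4,4a,9,10-tetrahydrophenanthren-2(3H)-one (C10=C11 enone; C12 ketone), via ring A ketol 11 (not isolated)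
Conditions: NaOMe, MeOH, 60 °C
Reagents that add atoms: none
Why: Intramolecular aldol condensation (second half of the Robinson annulation) of the ethyl ketone methylene onto the tetralone carbonyl closes ring A and dehydrates to the tetrasubstituted enone, while quaternary C1 cannot epimerise.

**Step 6**
Reactants: 12 tricyclic enone
Product: 14 cross-conjugated 10,13-dien-12-one, via TMS dienol ether 13 (not isolated)
Conditions: LiN(iPr)2, THF, −78 °C; TMSCl; then Pd(OAc)2 (1.1 equiv), MeCN, 25 °C
Reagents that add atoms: none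
Why: Kinetic deprotonation at C13 and silylation give the cross-conjugated silyl dienol ether, and Saegusa–Ito oxidation with divalent palladium (β-hydride elimination from the palladium enolate) should install C13=C14 without touching the benzylic C8 methylene.

**Step 7**
Reactants: 14 cross-conjugated 10,13-dien-12-one
Product: 15 13α,14α-epoxy-10-en-12-one
Conditions: 30% H2O2, NaOH (0.3 equiv), MeOH, 0 °C
Reagents that add atoms: hydrogen peroxide OO
Why: Weitz–Scheffer nucleophilic epoxidation adds hydroperoxide to C14 of the less substituted enone (the tetrasubstituted C10 terminus is inert) from the face opposite the axial C1 methyl, which sets the C14 oxygen α.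

**Step 8**
Reactants: 15 13α,14α-epoxy-10-en-12-one
Product: 16 14α-hydroxy-10-en-12-one
Conditions: SmI2 (2.2 equiv), THF/MeOH, −90 °C
Reagents that add atoms: none
Why: Single-electron reduction of the ketone by SmI2 cleaves the adjacent C13–O bond (reductive opening of an α,β-epoxy ketone) and methanol protonates the samarium enolate, so C14 is retained and the dehydration-prone β-hydroxy enone forms under neutral conditions.

**Step 9**
Reactants: 16 14α-hydroxy-10-en-12-one
Product: 17 10-ene-12β,14α-diol
Conditions: Me4NBH(OAc)3, MeCN/AcOH (1:1), −30 °C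
Reagents that add atoms: none
Why: Evans–Saksena reduction, in which the C14 hydroxyl exchanges onto boron and delivers hydride internally to the α face of the C12 carbonyl, should give the 12β alcohol anti to the 14α hydroxyl by 1,2-addition.

**Step 10**
Reactants: 17 10-ene-12β,14α-diol
Product: 18 12β-tert-butyldimethylsilyl ether of 17 (14α-OH free)
Conditions: TBSCl (1.1 equiv), imidazole, DMF, 0 °C
Reagents that add atoms: tert-butyldimethylsilyl chloride CC(C)(C)[Si](C)(C)Cl
Why: Silylation should be selective for the allylic pseudo-equatorial C12 hydroxyl because the C14 hydroxyl is axial and neopentylic next to quaternary C1.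

**Step 11**
Reactants: 18 12β-silyl ether 14α-ol
Product: 19 trans-fused 10α-H 11β-methyl 12β-silyloxy 14α-ol
Conditions: H2 (1–5 bar), [Ir(cod)(PCy3)(py)]PF6 (10 mol %), CH2Cl2, 25 °C
Reagents that add atoms: none
Why: Hydroxyl-directed hydrogenation, in which the cationic monovalent iridium catalyst binds the free homoallylic 14α hydroxyl and adds both hydrogens to the α face of the tetrasubstituted C10=C11 bond (the β face also carries the C12 silyl ether), sets the trans ring fusion and the axial 11β-methyl group.

**Step 12**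
Reactants: 19 trans-fused 14α-ol
Product: 20 14α-pivalate of 19
Conditions: PivCl, DMAP, pyridine, 60 °C
Reagents that add atoms: pivaloyl chloride CC(C)(C)C(=O)Cl
Why: DMAP-catalysed acylation masks the C14 hydroxyl as an ester without α-hydrogens that survives oxidation and strong base and is designed to fall off in the later dissolving-metal step.

**Step 13**
Reactants: 20 14α-pivalate
Product: 21 C8 aryl ketone
Conditions: CrO3, 3,5-dimethylpyrazole, CH2Cl2, −20 °C
Reagents that add atoms: chromium trioxide O=[Cr](=O)=O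
Why: Benzylic C–H oxidation by the CrO3–dimethylpyrazole complex should occur at C8 because it is the only benzylic methylene (C1 is quaternary), as in the C6 oxidation of estrogen methyl ethers.

**Step 14**
Reactants: 21 C8 aryl ketone
Product: 22 C8 triethylsilyl enol ether (C8=C9)
Conditions: TESOTf, Et3N, CH2Cl2, 0 °C
Reagents that add atoms: triethylsilyl triflate CC[Si](CC)(CC)OS(=O)(=O)C(F)(F)F
Why: Soft enolisation of the aryl ketone toward its only α-methylene (C9) gives the silyl enol ether regiospecifically (silyl enol ether formation).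

**Step 15**
Reactants: 22 C8 triethylsilyl enol ether
Product: 24 9α-triethylsilyloxy C8 ketone, via silyloxy epoxide 23 (not isolated)
Conditions: mCPBA, NaHCO3, CH2Cl2, −20 to 0 °C
Reagents that add atoms: 3-chloroperoxybenzoic acid OOC(=O)c1cccc(Cl)c1
Why: Rubottom oxidation, in which the peracid epoxidises the enol ether from the α face away from the axial C1 methyl and the silyloxy epoxide opens with 1,4-silyl shift, should give the 9α-silyloxy ketone with the new group equatorial and therefore stable to epimerisation.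

**Step 16**
Reactants: 24 9α-triethylsilyloxy C8 ketone; 25 propanoic acid
Product: 27 C8 tertiary carbinol acid (8α-OH; C17 epimers), via dilithium enediolate 26 (not isolated)
Conditions: 25, LiN(iPr)2 (2.1 equiv), THF, 0 °C; then 24, −78 to −30 °C; AcOH, −78 °C
Reagents that add atoms: none
Why: Aldol addition of the carboxylic acid dianion to the C8 ketone from the β face, equatorial and anti to the adjacent 9α-silyloxy group, should give the 8α tertiary carbinol as a dianionic aldolate that resists retro-aldol cleavage, C17 being formed as a mixture that is corrected in step 24.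

**Step 17**
Reactants: 27 C8 tertiary carbinol acid
Product: 29 β,γ-unsaturated C5 keto acid (C2=C7; 14α-OH free), via dienol ether acid 28 (not isolated)
Conditions: LiN(SiMe3)2 (2.1 equiv), THF, −78 °C; Li, NH3 (l), t-BuOH, −78 to −33 °C; isoprene then NH4Cl; then (CO2H)2 on wet SiO2, CH2Cl2, 25 °C
Reagents that add atoms: water O
Why: Birch reduction of the anisole ring on the pre-formed benzylic alkoxide carboxylate (so that C8–O hydrogenolysis and carboxyl reduction are suppressed) protonates the unsubstituted C3 and C6 positions, leaves the C4=C5 enol ether and the tetrasubstituted C2=C7 bond and cleaves the pivalate in the same pot, and mild oxalic acid hydrolysis then gives the C5 ketone without moving C2=C7 into conjugation.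

**Step 18**
Reactants: 29 β,γ-unsaturated C5 keto acid
Product: 30 methyl ester of 29
Conditions: TMSCHN2, PhMe/MeOH (4:1), 0 °C
Reagents that add atoms: (trimethylsilyl)diazomethane C[Si](C)(C)C=[N+]=[N-]
Why: O-Methylation of the acid with the diazoalkane is neutral and fast, so the β,γ-unsaturated ketone, the silyl ethers and the β-hydroxy acid unit are not disturbed.

**Step 19**
Reactants: 30 keto methyl ester
Product: 32 bis-TMS dienyl triflate (C5–OTf; C5=C6 and C2=C7), via bis-TMS ketone 31 (not isolated)
Conditions: N-(trimethylsilyl)imidazole, CH2Cl2, 40 °C; evaporate; then LiN(SiMe3)2 (1.1 equiv), THF, −78 °C; 2-[N,N-bis(trifluoromethylsulfonyl)amino]-5-chloropyridine, −78 °C; aq NH4Cl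
Reagents that add atoms: N-(trimethylsilyl)imidazole C[Si](C)(C)n1ccnc1; 2-[N,N-bis(trifluoromethylsulfonyl)amino]-5-chloropyridine FC(F)(F)S(=O)(=O)N(c1ccc(Cl)cn1)S(=O)(=O)C(F)(F)F
Why: Transient silylation of both hydroxyls removes the aldolate that could fragment under base, after which the amide base takes the most acidic proton at C6 (flanked by the carbonyl and C2=C7) and O-sulfonylation of the extended dienolate gives the conjugated dienyl triflate (enol triflate formation).

**Step 20**
Reactants: 32 bis-TMS dienyl triflate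
Product: 34 tricyclic cyclohexa-1,3-diene ester (8α,14α-diol), via bis-TMS dienoate 33 (not isolated)
Conditions: CO (1 atm), Pd(OAc)2 (5 mol %), PPh3 (10 mol %), Et3N, MeOH/DMF, 50 °C; then citric acid, MeOH, 25 °C
Reagents that add atoms: carbon monoxide [C-]#[O+]; methanol CO
Why: Oxidative addition of the dienyl triflate to zerovalent palladium, CO insertion and methanolysis of the acyl palladium (alkoxycarbonylation of an enol triflate) install C16 as the C5 ester, and citric acid methanolysis then frees the C8 and C14 hydroxyls while the triethylsilyl and tert-butyldimethylsilyl ethers stay.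

**Step 21**
Reactants: 34 tricyclic cyclohexa-1,3-diene ester
Product: 37 ten-membered 2,7-diketone with cis C5=C6 enoate, via primary ozonide 35 (not isolated), via secondary ozonide 36 (not isolated)
Conditions: O3, CH2Cl2, NaHCO3, Sudan Red 7B (indicator), −78 °C; then Me2S, −78 to 25 °C
Reagents that add atoms: ozone [O-][O+]=O
Why: Ozone adds as a 1,3-dipole across the tetra-alkylated C2=C7 bond to give primary ozonide 35, which cycloreverts to a tethered ketone and carbonyl oxide that reclose to secondary ozonide 36, and dimethyl sulfide reduces this to the C2 and C7 ketones. The closest known reaction type is the ozonolytic cleavage of the ring-fusion alkene of octalins to cyclodecane-1,6-diones, combined with the known preference of ozone for the γ,δ bond of a dienoate. No ring is closed by bond formation: the ten-membered ring C1–C10 arises by scission of the bond shared by rings B and C, so no macrocyclisation is needed and the C5=C6 enoate is delivered cis as it was in the six-membered ring. No stereocentre is created (C2 and C7 become trigonal) and C1, C8, C9, C10, C11, C12 and C14 are untouched. The step needs chemoselectivity for C2=C7 over C5=C6, which the substrate secures because the C5 ester depletes its own double bond while C2=C7 is the most substituted and most electron-rich alkene, and the first cleavage makes C5=C6 an even poorer ene-dione alkene; indicator dye and buffer guard against over-oxidation and acid-promoted transannular aldolisation.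

**Step 22**
Reactants: 37 ten-membered 2,7-diketone
Product: 39 γ-lactone 2-ketone (C17 epimers), via 7-hydroxy 2-ketone 38 (not isolated)
Conditions: NaBH4, CeCl3·7H2O, MeOH/THF, −78 °C; then PPTS (cat.), PhMe, 50 °C
Reagents that add atoms: none
Why: Luche reduction, with cerium held between the C7 carbonyl and the C8 hydroxyl, should direct 1,2-attack of hydride from the peripheral face of the ten-membered ring (the side of the exocyclic C17 chain, the ring body lying on the C9 side) to give the 7,8-anti diol, whose C7 hydroxyl then closes the γ-lactone on the C18 ester under mild acid, while the hindered C2 ketone and the trans-disposed C16 ester do not compete.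

**Step 23**
Reactants: 39 γ-lactone 2-ketone
Product: 40 γ-lactone 2,14-diol (C17 epimers)
Conditions: Et2BOMe, THF/MeOH (4:1), −78 °C; NaBH4, −78 to −40 °C; then AcOH, MeOH azeotrope
Reagents that add atoms: none
Why: Narasaka–Prasad reduction, in which Et2BOMe ties the 14α hydroxyl and the C2 carbonyl into a six-membered boron chelate fused to ring A with C10 axial on the chelate, should let external hydride attack C2 axially from the opposite face and give the 2,14-syn diol.

**Step 24**
Reactants: 40 γ-lactone 2,14-diol (C17 epimers)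
Product: 41 γ-lactone 2,14-diol with C17 fixed
Conditions: DBU, PhMe, 25 °C
Reagents that add atoms: none
Why: Reversible deprotonation α to the lactone carbonyl (thermodynamic epimerisation) should funnel both C17 epimers to the isomer with the methyl group trans to the bulky C9 ring carbon and cis to the small C8 hydroxyl.

**Step 25**
Reactants: 41 γ-lactone 2,14-diol
Product: 42 2,9,14-triol 12-silyl ether
Conditions: PPTS, MeOH/CH2Cl2, 0 to 25 °C
Reagents that add atoms: none
Why: Acid-catalysed methanolysis cleaves the triethylsilyl ether much faster than the tert-butyldimethylsilyl ether (selective desilylation), which exposes the C9 hydroxyl and keeps C12 masked.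

**Step 26**
Reactants: 42 2,9,14-triol 12-silyl ether
Product: 43 2,9,14-triacetate 12-silyl ether
Conditions: Ac2O, DMAP, Et3N, CH2Cl2, 25–40 °C
Reagents that add atoms: acetic anhydride CC(=O)OC(C)=O
Why: DMAP-catalysed acetylation esterifies the three secondary hydroxyls at C2, C9 and C14, whereas the tertiary C8 hydroxyl flanked by two fully substituted carbons should not react.

**Step 27**
Reactants: 43 2,9,14-triacetate 12-silyl ether
Product: 44 target CNP0233742.2
Conditions: HF·pyridine, pyridine, THF, 0 to 25 °C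
Reagents that add atoms: none
Why: Buffered fluoride desilylation removes the C12 silyl ether under weakly acidic conditions that avoid lactone opening and β-elimination, and the trans-1,3 relationship of the C12 hydroxyl and the C14 acetate precludes acyl migration.

**Compound list**
1 | 6-methoxy-2-tetralone | COc1ccc2c(c1)CCC(=O)C2 | starting material
2 | pyrrolidine | C1CCNC1 | starting material
3 | 1-(6-methoxy-3,4-dihydronaphthalen-2-yl)pyrrolidine | COc1ccc2C=C(N3CCCC3)CCc2c1 | intermediate
4 | iminium iodide of methylated enamine | COc1ccc2C(C)C(=[N+]3CCCC3)CCc2c1.[I-] | intermediate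
5 | racemic 6-methoxy-1-methyl-2-tetralone | COc1ccc2c(c1)CCC(=O)C2C | intermediate
6 | (R)-1-phenylethylamine | C[C@@H](N)c1ccccc1 | starting material
7 | (R)-1-phenylethyl imine of 5 | COc1ccc2c(c1)CCC(=N[C@H](C)c1ccccc1)C2C | intermediate
8 | ethyl vinyl ketone | C=CC(=O)CC | starting material
9 | Michael adduct imine | COc1ccc2c(c1)CCC(=N[C@H](C)c1ccccc1)[C@]2(C)CCC(=O)CC | intermediate
10 | (R)-6-methoxy-1-methyl-1-(3-oxopentyl)-3,4-dihydronaphthalen-2(1H)-one | COc1ccc2c(c1)CCC(=O)[C@]2(C)CCC(=O)CC | intermediate
11 | ring A ketol (aldol adduct) | COc1cc2CCC3(O)C(C)C(=O)CC[C@]3(C)c2cc1 | intermediate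
12 | (S)-7-methoxy-1,4a-dimethyl-4,4a,9,10-tetrahydrophenanthren-2(3H)-one | COc1cc2CCC3=C(C)C(=O)CC[C@]3(C)c2cc1 | intermediate
13 | TMS dienol ether (C12–OTMS, C12=C13) | COc1cc2CCC3=C(C)C(O[Si](C)(C)C)=CC[C@]3(C)c2cc1 | intermediate
14 | cross-conjugated 10,13-dien-12-one | COc1cc2CCC3=C(C)C(=O)C=C[C@]3(C)c2cc1 | intermediate
15 | 13α,14α-epoxy-10-en-12-one | COc1cc2CCC3=C(C)C(=O)[C@@H]4O[C@@H]4[C@]3(C)c2cc1 | intermediate
16 | 14α-hydroxy-10-en-12-one | COc1cc2CCC3=C(C)C(=O)C[C@H](O)[C@]3(C)c2cc1 | intermediate
17 | 10-ene-12β,14α-diol | COc1cc2CCC3=C(C)[C@@H](O)C[C@H](O)[C@]3(C)c2cc1 | intermediate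
18 | 12β-TBS ether, 14α-ol | COc1cc2CCC3=C(C)[C@@H](O[Si](C)(C)C(C)(C)C)C[C@H](O)[C@]3(C)c2cc1 | intermediate
19 | trans-fused 10α-H, 11β-methyl, 12β-OTBS, 14α-ol | COc1cc2CC[C@H]3[C@@H](C)[C@@H](O[Si](C)(C)C(C)(C)C)C[C@H](O)[C@]3(C)c2cc1 | intermediate
20 | 14α-pivalate of 19 | COc1cc2CC[C@H]3[C@@H](C)[C@@H](O[Si](C)(C)C(C)(C)C)C[C@H](OC(=O)C(C)(C)C)[C@]3(C)c2cc1 | intermediate
21 | C8 aryl ketone | COc1cc2C(=O)C[C@H]3[C@@H](C)[C@@H](O[Si](C)(C)C(C)(C)C)C[C@H](OC(=O)C(C)(C)C)[C@]3(C)c2cc1 | intermediate
22 | C8 triethylsilyl enol ether | COc1cc2C(O[Si](CC)(CC)CC)=C[C@H]3[C@@H](C)[C@@H](O[Si](C)(C)C(C)(C)C)C[C@H](OC(=O)C(C)(C)C)[C@]3(C)c2cc1 | intermediate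
23 | 8,9α-epoxide bearing 8-OTES (silyloxy epoxide) | COc1cc2[C@]4(O[Si](CC)(CC)CC)O[C@@H]4[C@H]3[C@@H](C)[C@@H](O[Si](C)(C)C(C)(C)C)C[C@H](OC(=O)C(C)(C)C)[C@]3(C)c2cc1 | intermediate
24 | 9α-triethylsilyloxy C8 ketone | COc1cc2C(=O)[C@H](O[Si](CC)(CC)CC)[C@H]3[C@@H](C)[C@@H](O[Si](C)(C)C(C)(C)C)C[C@H](OC(=O)C(C)(C)C)[C@]3(C)c2cc1 | intermediate
25 | propanoic acid | CCC(=O)O | starting material
26 | dilithium prop-1-ene-1,1-diolate | [Li+].[Li+].CC=C([O-])[O-] | intermediate
27 | C8 tertiary carbinol acid (C17 epimers) | COc1cc2[C@@](O)(C(C)C(=O)O)[C@H](O[Si](CC)(CC)CC)[C@H]3[C@@H](C)[C@@H](O[Si](C)(C)C(C)(C)C)C[C@H](OC(=O)C(C)(C)C)[C@]3(C)c2cc1 | intermediate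
28 | Birch dienol ether acid (C4=C5 enol ether, C2=C7, 14-OH) | COC=1CC=2[C@@](O)(C(C)C(=O)O)[C@H](O[Si](CC)(CC)CC)[C@H]3[C@@H](C)[C@@H](O[Si](C)(C)C(C)(C)C)C[C@H](O)[C@]3(C)C=2CC=1 | intermediate
29 | β,γ-unsaturated C5 keto acid | O=C1CC=2[C@@](O)(C(C)C(=O)O)[C@H](O[Si](CC)(CC)CC)[C@H]3[C@@H](C)[C@@H](O[Si](C)(C)C(C)(C)C)C[C@H](O)[C@]3(C)C=2CC1 | intermediate
30 | keto methyl ester | O=C1CC=2[C@@](O)(C(C)C(=O)OC)[C@H](O[Si](CC)(CC)CC)[C@H]3[C@@H](C)[C@@H](O[Si](C)(C)C(C)(C)C)C[C@H](O)[C@]3(C)C=2CC1 | intermediate
31 | 8,14-bis-TMS ether of 30 | O=C1CC=2[C@@](O[Si](C)(C)C)(C(C)C(=O)OC)[C@H](O[Si](CC)(CC)CC)[C@H]3[C@@H](C)[C@@H](O[Si](C)(C)C(C)(C)C)C[C@H](O[Si](C)(C)C)[C@]3(C)C=2CC1 | intermediate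
32 | bis-TMS dienyl triflate | FC(F)(F)S(=O)(=O)OC1=CC=2[C@@](O[Si](C)(C)C)(C(C)C(=O)OC)[C@H](O[Si](CC)(CC)CC)[C@H]3[C@@H](C)[C@@H](O[Si](C)(C)C(C)(C)C)C[C@H](O[Si](C)(C)C)[C@]3(C)C=2CC1 | intermediate
33 | bis-TMS dienoate | COC(=O)C1=CC=2[C@@](O[Si](C)(C)C)(C(C)C(=O)OC)[C@H](O[Si](CC)(CC)CC)[C@H]3[C@@H](C)[C@@H](O[Si](C)(C)C(C)(C)C)C[C@H](O[Si](C)(C)C)[C@]3(C)C=2CC1 | intermediate
34 | tricyclic cyclohexa-1,3-diene ester (8α,14α-diol) | COC(=O)C1=CC=2[C@@](O)(C(C)C(=O)OC)[C@H](O[Si](CC)(CC)CC)[C@H]3[C@@H](C)[C@@H](O[Si](C)(C)C(C)(C)C)C[C@H](O)[C@]3(C)C=2CC1 | intermediate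
35 | primary ozonide across C2–C7 | COC(=O)C1=CC2(OOOC23CC1)[C@@](O)(C(C)C(=O)OC)[C@H](O[Si](CC)(CC)CC)[C@H]4[C@@H](C)[C@@H](O[Si](C)(C)C(C)(C)C)C[C@H](O)[C@]34C | intermediate
36 | secondary ozonide bridging C2 and C7 | COC(=O)C1=CC2(OOC3(O2)CC1)[C@@](O)(C(C)C(=O)OC)[C@H](O[Si](CC)(CC)CC)[C@H]4[C@@H](C)[C@@H](O[Si](C)(C)C(C)(C)C)C[C@H](O)[C@]34C | intermediate
37 | ten-membered 2,7-diketone, cis C5=C6 enoate | COC(=O)/C1=C/C(=O)[C@@](O)(C(C)C(=O)OC)[C@H](O[Si](CC)(CC)CC)[C@H]2[C@@H](C)[C@@H](O[Si](C)(C)C(C)(C)C)C[C@H](O)[C@]2(C)C(=O)CC1 | intermediate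
38 | 7-hydroxy 2-ketone | COC(=O)/C1=C/[C@H](O)[C@@](O)(C(C)C(=O)OC)[C@H](O[Si](CC)(CC)CC)[C@H]2[C@@H](C)[C@@H](O[Si](C)(C)C(C)(C)C)C[C@H](O)[C@]2(C)C(=O)CC1 | intermediate
39 | γ-lactone 2-ketone (C17 epimers) | COC(=O)/C1=C/[C@@H]2OC(=O)C(C)[C@@]2(O)[C@H](O[Si](CC)(CC)CC)[C@H]2[C@@H](C)[C@@H](O[Si](C)(C)C(C)(C)C)C[C@H](O)[C@]2(C)C(=O)CC1 | intermediate
40 | γ-lactone 2,14-diol (C17 epimers) | COC(=O)/C1=C/[C@@H]2OC(=O)C(C)[C@@]2(O)[C@H](O[Si](CC)(CC)CC)[C@H]2[C@@H](C)[C@@H](O[Si](C)(C)C(C)(C)C)C[C@H](O)[C@]2(C)[C@H](O)CC1 | intermediate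
41 | γ-lactone 2,14-diol, C17 fixed | COC(=O)/C1=C/[C@@H]2OC(=O)[C@H](C)[C@@]2(O)[C@H](O[Si](CC)(CC)CC)[C@H]2[C@@H](C)[C@@H](O[Si](C)(C)C(C)(C)C)C[C@H](O)[C@]2(C)[C@H](O)CC1 | intermediate
42 | 2,9,14-triol 12-TBS ether | COC(=O)/C1=C/[C@@H]2OC(=O)[C@H](C)[C@@]2(O)[C@H](O)[C@H]2[C@@H](C)[C@@H](O[Si](C)(C)C(C)(C)C)C[C@H](O)[C@]2(C)[C@H](O)CC1 | intermediate
43 | 2,9,14-triacetate 12-TBS ether | COC(=O)/C1=C/[C@@H]2OC(=O)[C@H](C)[C@@]2(O)[C@H](OC(C)=O)[C@H]2[C@@H](C)[C@@H](O[Si](C)(C)C(C)(C)C)C[C@H](OC(C)=O)[C@]2(C)[C@H](OC(C)=O)CC1 | intermediate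
44 | CNP0233742.2 | COC(=O)/C1=C/[C@@H]2OC(=O)[C@H](C)[C@@]2(O)[C@H](OC(C)=O)[C@H]2[C@@H](C)[C@@H](O)C[C@H](OC(C)=O)[C@]2(C)[C@H](OC(C)=O)CC1 | target

**Step count and risks**
Total step count: 27. Longest linear sequence: 27 steps from 1 (the route is fully linear; 2, 6, 8 and 25 are purchased).

Most likely to fail, step 16: the strongly basic enediolate may deprotonate C9 of the hindered α-silyloxy aryl ketone instead of adding, or the adduct may revert on work-up. The fallback sets out from 24 and returns at 27. Addition of the weakly basic organocerium reagent from isopropenylmagnesium bromide and CeCl3 (THF, −78 °C) should give, by the same β-face attack, the isopropenyl carbinol F1. Hydroboration–oxidation of its 1,1-disubstituted alkene (BH3·THF, 0 °C; then NaBO3·4H2O) should give the 8,18-diol F2 as C17 epimers. Oxidation of the primary alcohol with TEMPO and PhI(OAc)2 in MeCN/H2O should then deliver acid 27.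

Second, step 19: silylation of the crowded tertiary C8 hydroxyl may stay incomplete, so that the aldolate fragments by retro-aldol under the amide base, or deprotonation may occur at C4 and lead to the unconjugated enol triflate. The fallback sets out from 30 and returns at 34. TMSOTf and Et3N (CH2Cl2, 0 °C) should cap both hydroxyls and, by soft thermodynamically controlled enolisation, convert the ketone into the conjugated tris-silyl dienol ether F3. Fluoride-catalysed sulfonyl transfer (C4F9SO2F, catalytic Bu4N[Ph3SiF2], THF, 0 °C) should then give the dienyl nonaflate F4 without any strong base. F4 would enter the carbonylation and citric acid methanolysis of step 20 and give 34.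

Third, step 22: the conformation of the ten-membered ring, not the chelate, may decide which face of the C7 ketone is open, so facial selectivity may be poor, and conjugate reduction of the doubly activated C5=C6 bond may compete. The fallback sets out from 37 and returns at 38. Substrate control is replaced by catalyst control: CBS reduction with the (R)-configured B-methyl oxazaborolidine and catecholborane (PhMe, −78 °C), in which the fully substituted C8 acts as the large group, should deliver hydride 1,2 to the face that gives the 7S alcohol 38. Lactonisation then follows as in the second half of step 22, and no compound outside the list is formed (F0).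

**Further compounds**
F1 | step 16 | isopropenyl carbinol (8α-OH, C8-isopropenyl) | COc1cc2[C@@](O)(C(C)=C)[C@H](O[Si](CC)(CC)CC)[C@H]3[C@@H](C)[C@@H](O[Si](C)(C)C(C)(C)C)C[C@H](OC(=O)C(C)(C)C)[C@]3(C)c2cc1
F2 | step 16 | 8,18-diol (C17 epimers) | COc1cc2[C@@](O)(C(C)CO)[C@H](O[Si](CC)(CC)CC)[C@H]3[C@@H](C)[C@@H](O[Si](C)(C)C(C)(C)C)C[C@H](OC(=O)C(C)(C)C)[C@]3(C)c2cc1
F3 | step 19 | tris-silyl dienol ether (C5–OTMS, 8,14-bis-TMS ether) | C[Si](C)(C)OC1=CC=2[C@@](O[Si](C)(C)C)(C(C)C(=O)OC)[C@H](O[Si](CC)(CC)CC)[C@H]3[C@@H](C)[C@@H](O[Si](C)(C)C(C)(C)C)C[C@H](O[Si](C)(C)C)[C@]3(C)C=2CC1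
F4 | step 19 | dienyl nonaflate (8,14-bis-TMS ether) | FC(F)(F)C(F)(F)C(F)(F)C(F)(F)S(=O)(=O)OC1=CC=2[C@@](O[Si](C)(C)C)(C(C)C(=O)OC)[C@H](O[Si](CC)(CC)CC)[C@H]3[C@@H](C)[C@@H](O[Si](C)(C)C(C)(C)C)C[C@H](O[Si](C)(C)C)[C@]3(C)C=2CC1
F0 | step 22 | none | none
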